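**Plan**

- Retrosynthetic cuts: (a) the bond from C8 of coumarin A to the styryl CH (Heck); (b) the pyranone of coumarin B at the lactone C–O and C3=C4, then the C4–C4a bond (formyl group); (c) the benzene ring of coumarin B at C4a–C8a and C5–C6, with C8–C8a opened, back to a 4-substituted 3-methoxycyclobutenone and methoxyacetylene; (d) the cyclobutenone to a ketene and a second methoxyacetylene; (e) the cyclohexene at C1–C6 and C2–C3 (Diels–Alder), after removal of the C1 methyl group.
- Enabling feature: C8 of coumarin B sits between the oxygen-bearing carbons C7 and C8a, C5 is oxygenated as well, and C8 carries the crowded bond to stereogenic cyclohexene C6 beside quaternary C1. This 1,3,5-trioxygenated ring with the alkyl group flanked by O and OMe is the pattern that a vinylketene/ynol ether benzannulation produces, so the hindered aryl–alkyl bond is present before the arene exists.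
- Forward order: cyclohexene (Diels–Alder) → C1 methyl, C1 vinyl and C6 acetic acid arm → cyclobutenone → benzene ring of coumarin B → pyranone of coumarin B → Heck union with 8-iodo-5,7-dimethoxycoumarin (coumarin A).
- Stereochemistry: C6 from the (R)-4-benzyloxazolidinone auxiliary in an endo Diels–Alder reaction; C1 from enolate methylation anti to the C6 side chain; the E alkene from the Heck reaction.

Key step: step 13

Remark 1: electrophilic iodination of 5,7-dimethoxycoumarin is taken to occur at C8 (ortho to the C7 methoxy group and the ring oxygen, para to the C5 methoxy group, and less hindered than C6).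
Remark 2: in the text C1 (quaternary) and C6 (aryl-bearing) are the cyclohexene carbons of the target; systematic names use their own locants, and CIP descriptors change along the route only because substituent priorities change, not because a centre is inverted.

**Route**

Step 1
Reactants: 1 tert-butyl(but-3-yn-1-yloxy)dimethylsilane; 2 2-bromopropene
Product: 4 tert-butyldimethyl{[(3E)-5-methylhexa-3,5-dien-1-yl]oxy}silane, via alkenylzirconocene chloride 3 (not isolated)
Conditions: Cp2Zr(H)Cl, THF, rt; then 2, Pd(PPh3)4 (5 mol %), rt → 40 °C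
Reagents that add atoms: none
Why: Hydrozirconation adds Zr–H syn across the terminal alkyne with zirconium on the terminal carbon, and Negishi-type palladium-catalysed coupling of the (E)-alkenylzirconocene with the alkenyl bromide proceeds with retention, so the (E)-diene is expected.

Step 2
Reactants: 5 (4R)-4-benzyl-1,3-oxazolidin-2-one; 6 acryloyl chloride
Product: 7 (4R)-4-benzyl-3-(prop-2-enoyl)-1,3-oxazolidin-2-one
Conditions: Et3N, LiCl, THF, −20 °C → rt
Reagents that add atoms: none
Why: N-acylation of an Evans oxazolidinone under LiCl/Et3N activation is a mild standard route to N-enoyl imides and avoids the strongly basic conditions that polymerise acrylates.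

Step 3
Reactants: 4 tert-butyldimethyl{[(3E)-5-methylhexa-3,5-dien-1-yl]oxy}silane; 7 (4R)-4-benzyl-3-(prop-2-enoyl)-1,3-oxazolidin-2-one
Product: 8 (4R)-4-benzyl-3-{[(1S,2R)-2-[2-(tert-butyldimethylsilyloxy)ethyl]-4-methylcyclohex-3-en-1-yl]carbonyl}-1,3-oxazolidin-2-one
Conditions: Et2AlCl (1.4 equiv), CH2Cl2, −78 °C
Reagents that add atoms: none
Why: In this Evans auxiliary-controlled Diels–Alder reaction Et2AlCl chelates both imide carbonyls and locks the s-cis enoyl unit, the benzyl group shields one face so the diene adds endo to the Cα-re face, and the 1-alkyl and 3-methyl groups of the diene both direct the "ortho/para" regiochemistry; this sets C6, while the C1 centre formed here is erased in step 5.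

Step 4
Reactants: 8 the Diels–Alder imide
Product: 9 methyl (1S,2R)-2-[2-(tert-butyldimethylsilyloxy)ethyl]-4-methylcyclohex-3-ene-1-carboxylate
Conditions: MeOMgBr (from MeMgBr and MeOH), MeOH–CH2Cl2, 0 °C → rt
Reagents that add atoms: methanol, CO
Why: Transesterification with MeOMgBr attacks the exocyclic imide carbonyl and releases the auxiliary for recovery; epimerisation at C1 is harmless because that centre is planarised in the next step.

Step 5
Reactants: 9 methyl (1S,2R)-2-[2-(tert-butyldimethylsilyloxy)ethyl]-4-methylcyclohex-3-ene-1-carboxylate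
Product: 11 methyl (1S,2R)-2-[2-(tert-butyldimethylsilyloxy)ethyl]-1,4-dimethylcyclohex-3-ene-1-carboxylate, via lithium enolate 10 (not isolated)
Conditions: LiN(i-Pr)2, THF, −78 °C; MeI, −78 → 0 °C
Reagents that add atoms: iodomethane, CI
Why: In this ester enolate alkylation allylic 1,3-strain in the exocyclic enolate places the C6 side chain pseudoaxial, so MeI should add to the opposite face, putting the new methyl group trans to the side chain and fixing quaternary C1 with the relative configuration of the target.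

Step 6
Reactants: 11 methyl (1S,2R)-2-[2-(tert-butyldimethylsilyloxy)ethyl]-1,4-dimethylcyclohex-3-ene-1-carboxylate
Product: 12 {(1S,2R)-2-[2-(tert-butyldimethylsilyloxy)ethyl]-1,4-dimethylcyclohex-3-en-1-yl}methanol
Conditions: LiAlH4, Et2O, 0 °C
Reagents that add atoms: none
Why: Hydride reduction of the hindered ester with LiAlH4 gives the neopentyl alcohol and leaves the silyl ether and the alkene untouched.

Step 7
Reactants: 12 {(1S,2R)-2-[2-(tert-butyldimethylsilyloxy)ethyl]-1,4-dimethylcyclohex-3-en-1-yl}methanol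
Product: 13 (1S,2R)-2-[2-(tert-butyldimethylsilyloxy)ethyl]-1,4-dimethylcyclohex-3-ene-1-carbaldehyde
Conditions: Dess–Martin periodinane, CH2Cl2, rt
Reagents that add atoms: none
Why: Dess–Martin oxidation works under near-neutral conditions, and the aldehyde has no α-hydrogen, so it cannot epimerise.

Step 8
Reactants: 13 (1S,2R)-2-[2-(tert-butyldimethylsilyloxy)ethyl]-1,4-dimethylcyclohex-3-ene-1-carbaldehyde
Product: 14 tert-butyl{2-[(1R,6R)-6-ethenyl-3,6-dimethylcyclohex-2-en-1-yl]ethoxy}dimethylsilane
Conditions: Ph3PCH3Br, KOtBu, THF, 0 → 60 °C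
Reagents that add atoms: methyltriphenylphosphonium bromide, C[P+](c1ccccc1)(c1ccccc1)c1ccccc1.[Br-]
Why: Wittig methylenation with the small unstabilised ylide is reliable for α-quaternary aldehydes and installs the C1 vinyl group that is arylated at the end.

Step 9
Reactants: 14 tert-butyl{2-[(1R,6R)-6-ethenyl-3,6-dimethylcyclohex-2-en-1-yl]ethoxy}dimethylsilane
Product: 15 2-[(1R,6R)-6-ethenyl-3,6-dimethylcyclohex-2-en-1-yl]ethan-1-ol
Conditions: n-Bu4NF, THF, rt
Reagents that add atoms: none
Why: Fluoride-induced cleavage of the primary silyl ether is selective and does not affect the alkenes.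

Step 10
Reactants: 15 2-[(1R,6R)-6-ethenyl-3,6-dimethylcyclohex-2-en-1-yl]ethan-1-ol
Product: 17 2-[(1R,6R)-6-ethenyl-3,6-dimethylcyclohex-2-en-1-yl]acetic acid, via aldehyde 16 (not isolated)
Conditions: TEMPO (20 mol %), PhI(OAc)2 (2.2 equiv), MeCN–H2O, rt
Reagents that add atoms: water, O
Why: Oxoammonium (TEMPO/PhI(OAc)2) oxidation in aqueous acetonitrile takes the primary alcohol through the aldehyde hydrate to the acid without touching either alkene.

Step 11
Reactants: 18 2-chloro-1,1-dimethoxyethane
Product: 21 methoxyethyne (methoxyacetylene), via 1-chloro-2-methoxyethene 19 (not isolated), via sodium methoxyacetylide 20 (not isolated)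
Conditions: NaNH2 (3 equiv), liquid NH3, −33 °C; then aq. NH4Cl, −70 °C; distil, keep as a cold solution
Reagents that add atoms: none
Why: Twofold base-induced elimination (methanol, then HCl) with NaNH2 in liquid ammonia is the standard preparation of alkoxyacetylenes, and the acetylide is protonated on quench.

Step 12
Reactants: 17 2-[(1R,6R)-6-ethenyl-3,6-dimethylcyclohex-2-en-1-yl]acetic acid; 21 methoxyethyne
Product: 24 4-[(1S,6R)-6-ethenyl-3,6-dimethylcyclohex-2-en-1-yl]-3-methoxycyclobut-2-en-1-one, via acid chloride 22 (not isolated), via ketene 23 (not isolated)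
Conditions: (COCl)2, DMF (cat.), CH2Cl2, 0 °C → rt, concentrate; then 21 (3 equiv), Et3N, Et2O, 0 °C → rt
Reagents that add atoms: none
Why: Et3N dehydrochlorinates the acid chloride to the aldoketene, which is trapped in situ by the electron-rich ynol ether in a [2+2] cycloaddition whose polarity (ketene carbonyl carbon to the CH terminus of the ynol ether) gives the 4-substituted 3-methoxycyclobutenone; the new ring centre forms as a mixture, which is irrelevant because it becomes aromatic C8.

Step 13
Reactants: 24 4-[(1S,6R)-6-ethenyl-3,6-dimethylcyclohex-2-en-1-yl]-3-methoxycyclobut-2-en-1-one; 21 methoxyethyne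
Product: 29 2-[(1R,6R)-6-ethenyl-3,6-dimethylcyclohex-2-en-1-yl]-3,5-dimethoxyphenol, via vinylketene 25 (not isolated), via 4-alkenylcyclobutenone 26 (not isolated), via dienylketene 27 (not isolated), via cyclohexadienone 28 (not isolated)
Conditions: 21 (3 equiv), toluene, sealed tube, 80 °C, then 110 °C
Reagents that add atoms: none
Why: On heating, cyclobutenone 24 should undergo four-electron conrotatory ring opening, the ring substituent turning outward, to vinylketene 25, whose ketene C=C adds to methoxyacetylene in a [2+2] cycloaddition with the CH terminus of the ynol ether bonding to the ketene carbonyl carbon, giving 26. A second four-electron opening gives dienylketene 27, which closes the benzene ring of coumarin B by thermal six-electron disrotatory electrocyclisation (former ketene carbon to the carbon bearing the cyclohexenyl group) to 28, and tautomerisation delivers phenol 29. This is a Danheiser benzannulation, closest to the known union of 3-oxygenated cyclobutenones with ynol ethers to give resorcinol monoethers. No stereocentre is formed, and C1 and C6 of the cyclohexene are remote spectators under these neutral thermal conditions. The only selectivity needed is regiochemical and is fixed by the polarity of the ketene–ynol ether addition: the ketene carbonyl carbon becomes C8a (OH), the alkyne CH becomes C4a, the alkyne C–OMe becomes C5, and cyclobutenone C2, C3 (OMe) and C4 become C6, C7 and C8, so the cyclohexenyl group ends between OH and OMe with the second OMe para. Excess ynol ether in a sealed tube keeps the bimolecular step ahead of ketene dimerisation and of acylation of the product phenol by the vinylketene.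

Step 14
Reactants: 29 2-[(1R,6R)-6-ethenyl-3,6-dimethylcyclohex-2-en-1-yl]-3,5-dimethoxyphenol
Product: 31 3-[(1R,6R)-6-ethenyl-3,6-dimethylcyclohex-2-en-1-yl]-2-hydroxy-4,6-dimethoxybenzaldehyde, via hydroxymethylphenol 30 (not isolated)
Conditions: MgCl2, Et3N, (CH2O)n, MeCN, reflux
Reagents that add atoms: formaldehyde (as paraformaldehyde), C=O
Why: In this magnesium-mediated ortho-formylation (Casnati–Skattebøl type) the magnesium phenoxide delivers formaldehyde only to the free position ortho to oxygen (future C4a), not to the position between the two methoxy groups, and hydride transfer to a second formaldehyde gives the salicylaldehyde.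

Step 15
Reactants: 31 3-[(1R,6R)-6-ethenyl-3,6-dimethylcyclohex-2-en-1-yl]-2-hydroxy-4,6-dimethoxybenzaldehyde
Product: 33 8-[(1R,6R)-6-ethenyl-3,6-dimethylcyclohex-2-en-1-yl]-5,7-dimethoxy-2H-chromen-2-one, via ethyl hydroxycinnamate 32 (not isolated)
Conditions: Ph3P=CHCO2Et, PhNEt2, reflux
Reagents that add atoms: ethyl (triphenylphosphoranylidene)acetate, CCOC(=O)C=P(c1ccccc1)(c1ccccc1)c1ccccc1
Why: Wittig olefination with the stabilised ylide, followed by thermal E/Z equilibration and lactonisation of the cinnamate in refluxing N,N-diethylaniline, is the classical coumarin synthesis from salicylaldehydes and closes the pyranone of coumarin B.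

Step 16
Reactants: 34 5,7-dimethoxy-2H-chromen-2-one
Product: 35 8-iodo-5,7-dimethoxy-2H-chromen-2-one
Conditions: N-iodosuccinimide, CF3CO2H (cat.), MeCN, rt
Reagents that add atoms: N-iodosuccinimide, O=C1CCC(=O)N1I
Why: In this electrophilic aromatic iodination C8 is activated by the ortho C7 methoxy group, the ortho ring oxygen and the para C5 methoxy group, and is less hindered than C6, which lies between two methoxy groups.

Step 17
Reactants: 33 8-[(1R,6R)-6-ethenyl-3,6-dimethylcyclohex-2-en-1-yl]-5,7-dimethoxy-2H-chromen-2-one; 35 8-iodo-5,7-dimethoxy-2H-chromen-2-one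
Product: 36 5,7-dimethoxy-8-[(1R,6R)-6-[(E)-2-(5,7-dimethoxy-2-oxo-2H-chromen-8-yl)ethenyl]-3,6-dimethylcyclohex-2-en-1-yl]-2H-chromen-2-one (CNP0164660.2)
Conditions: Pd(OAc)2 (10 mol %), n-Bu4NCl, NaHCO3, DMF, 80 °C
Reagents that add atoms: none
Why: In this Mizoroki–Heck reaction the arylpalladium species adds its aryl group to the terminal carbon of the monosubstituted alkene, and because C1 is quaternary, syn β-hydride elimination can only use the benzylic hydrogen, giving the E-styrene without double-bond migration; the ring alkene and the coumarin C3=C4 bonds are too hindered to compete.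

**Compound list**

1 | tert-butyl(but-3-yn-1-yloxy)dimethylsilane | C#CCCO[Si](C)(C)C(C)(C)C | starting material
2 | 2-bromopropene | CC(Br)=C | starting material
3 | chlorobis(cyclopentadienyl)[(1E)-4-(tert-butyldimethylsilyloxy)but-1-en-1-yl]zirconium | CC(C)(C)[Si](C)(C)OCC/C=C/[Zr](Cl)(C1C=CC=C1)C1C=CC=C1 | intermediate (not isolated)
4 | tert-butyldimethyl{[(3E)-5-methylhexa-3,5-dien-1-yl]oxy}silane | CC(=C)/C=C/CCO[Si](C)(C)C(C)(C)C | intermediate
5 | (4R)-4-benzyl-1,3-oxazolidin-2-one | O=C1N[C@H](Cc2ccccc2)CO1 | starting material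
6 | acryloyl chloride | C=CC(=O)Cl | starting material
7 | (4R)-4-benzyl-3-(prop-2-enoyl)-1,3-oxazolidin-2-one | C=CC(=O)N1[C@H](Cc2ccccc2)COC1=O | intermediate
8 | (4R)-4-benzyl-3-{[(1S,2R)-2-[2-(tert-butyldimethylsilyloxy)ethyl]-4-methylcyclohex-3-en-1-yl]carbonyl}-1,3-oxazolidin-2-one | O=C1OC[C@@H](Cc2ccccc2)N1C(=O)[C@H]1CCC(C)=C[C@H]1CCO[Si](C)(C)C(C)(C)C | intermediate
9 | methyl (1S,2R)-2-[2-(tert-butyldimethylsilyloxy)ethyl]-4-methylcyclohex-3-ene-1-carboxylate | COC(=O)[C@H]1CCC(C)=C[C@H]1CCO[Si](C)(C)C(C)(C)C | intermediate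
10 | lithium {(2R)-2-[2-(tert-butyldimethylsilyloxy)ethyl]-4-methylcyclohex-3-en-1-ylidene}(methoxy)methanolate | [Li+].COC([O-])=C1CCC(C)=C[C@H]1CCO[Si](C)(C)C(C)(C)C | intermediate (not isolated)
11 | methyl (1S,2R)-2-[2-(tert-butyldimethylsilyloxy)ethyl]-1,4-dimethylcyclohex-3-ene-1-carboxylate | COC(=O)[C@@]1(C)CCC(C)=C[C@H]1CCO[Si](C)(C)C(C)(C)C | intermediate
12 | {(1S,2R)-2-[2-(tert-butyldimethylsilyloxy)ethyl]-1,4-dimethylcyclohex-3-en-1-yl}methanol | OC[C@@]1(C)CCC(C)=C[C@H]1CCO[Si](C)(C)C(C)(C)C | intermediate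
13 | (1S,2R)-2-[2-(tert-butyldimethylsilyloxy)ethyl]-1,4-dimethylcyclohex-3-ene-1-carbaldehyde | O=C[C@@]1(C)CCC(C)=C[C@H]1CCO[Si](C)(C)C(C)(C)C | intermediate
14 | tert-butyl{2-[(1R,6R)-6-ethenyl-3,6-dimethylcyclohex-2-en-1-yl]ethoxy}dimethylsilane | C=C[C@@]1(C)CCC(C)=C[C@H]1CCO[Si](C)(C)C(C)(C)C | intermediate
15 | 2-[(1R,6R)-6-ethenyl-3,6-dimethylcyclohex-2-en-1-yl]ethan-1-ol | C=C[C@@]1(C)CCC(C)=C[C@H]1CCO | intermediate
16 | 2-[(1R,6R)-6-ethenyl-3,6-dimethylcyclohex-2-en-1-yl]acetaldehyde | C=C[C@@]1(C)CCC(C)=C[C@H]1CC=O | intermediate (not isolated)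
17 | 2-[(1R,6R)-6-ethenyl-3,6-dimethylcyclohex-2-en-1-yl]acetic acid | C=C[C@@]1(C)CCC(C)=C[C@H]1CC(=O)O | intermediate
18 | 2-chloro-1,1-dimethoxyethane | COC(CCl)OC | starting material
19 | 1-chloro-2-methoxyethene | COC=CCl | intermediate (not isolated)
20 | sodium methoxyacetylide | [Na+].[C-]#COC | intermediate (not isolated)
21 | methoxyethyne | COC#C | intermediate
22 | 2-[(1R,6R)-6-ethenyl-3,6-dimethylcyclohex-2-en-1-yl]acetyl chloride | C=C[C@@]1(C)CCC(C)=C[C@H]1CC(=O)Cl | intermediate (not isolated)
23 | 2-[(1S,6R)-6-ethenyl-3,6-dimethylcyclohex-2-en-1-yl]ethen-1-one | C=C[C@@]1(C)CCC(C)=C[C@H]1C=C=O | intermediate (not isolated)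
24 | 4-[(1S,6R)-6-ethenyl-3,6-dimethylcyclohex-2-en-1-yl]-3-methoxycyclobut-2-en-1-one (both epimers at the four-membered ring) | C=C[C@@]1(C)CCC(C)=C[C@H]1C1C(=O)C=C1OC | intermediate
25 | (3Z)-4-[(1S,6R)-6-ethenyl-3,6-dimethylcyclohex-2-en-1-yl]-3-methoxybuta-1,3-dien-1-one | C=C[C@@]1(C)CCC(C)=C[C@H]1/C=C(OC)/C=C=O | intermediate (not isolated)
26 | 4-{(Z)-2-[(1S,6R)-6-ethenyl-3,6-dimethylcyclohex-2-en-1-yl]-1-methoxyethenyl}-3-methoxycyclobut-2-en-1-one | C=C[C@@]1(C)CCC(C)=C[C@H]1/C=C(OC)/C1C(=O)C=C1OC | intermediate (not isolated)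
27 | (3E,5Z)-6-[(1S,6R)-6-ethenyl-3,6-dimethylcyclohex-2-en-1-yl]-3,5-dimethoxyhexa-1,3,5-trien-1-one | C=C[C@@]1(C)CCC(C)=C[C@H]1/C=C(OC)/C=C(OC)\C=C=O | intermediate (not isolated)
28 | 6-[(1S,6R)-6-ethenyl-3,6-dimethylcyclohex-2-en-1-yl]-3,5-dimethoxycyclohexa-2,4-dien-1-one | C=C[C@@]1(C)CCC(C)=C[C@H]1C1C(=O)C=C(OC)C=C1OC | intermediate (not isolated)
29 | 2-[(1R,6R)-6-ethenyl-3,6-dimethylcyclohex-2-en-1-yl]-3,5-dimethoxyphenol | C=C[C@@]1(C)CCC(C)=C[C@H]1c1c(O)cc(OC)cc1OC | intermediate
30 | 2-[(1R,6R)-6-ethenyl-3,6-dimethylcyclohex-2-en-1-yl]-6-(hydroxymethyl)-3,5-dimethoxyphenol (formed as its magnesium phenoxide) | C=C[C@@]1(C)CCC(C)=C[C@H]1c1c(O)c(CO)c(OC)cc1OC | intermediate (not isolated)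
31 | 3-[(1R,6R)-6-ethenyl-3,6-dimethylcyclohex-2-en-1-yl]-2-hydroxy-4,6-dimethoxybenzaldehyde | C=C[C@@]1(C)CCC(C)=C[C@H]1c1c(O)c(C=O)c(OC)cc1OC | intermediate
32 | ethyl 3-{3-[(1R,6R)-6-ethenyl-3,6-dimethylcyclohex-2-en-1-yl]-2-hydroxy-4,6-dimethoxyphenyl}prop-2-enoate (E/Z mixture) | C=C[C@@]1(C)CCC(C)=C[C@H]1c1c(O)c(C=CC(=O)OCC)c(OC)cc1OC | intermediate (not isolated)
33 | 8-[(1R,6R)-6-ethenyl-3,6-dimethylcyclohex-2-en-1-yl]-5,7-dimethoxy-2H-chromen-2-one | C=C[C@@]1(C)CCC(C)=C[C@H]1c1c(OC)cc(OC)c2ccc(=O)oc12 | intermediate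
34 | 5,7-dimethoxy-2H-chromen-2-one | COc1cc(OC)c2ccc(=O)oc2c1 | starting material
35 | 8-iodo-5,7-dimethoxy-2H-chromen-2-one | COc1cc(OC)c2ccc(=O)oc2c1I | intermediate
36 | 5,7-dimethoxy-8-[(1R,6R)-6-[(E)-2-(5,7-dimethoxy-2-oxo-2H-chromen-8-yl)ethenyl]-3,6-dimethylcyclohex-2-en-1-yl]-2H-chromen-2-one | COc1cc(OC)c2ccc(=O)oc2c1/C=C/[C@@]1(C)CCC(C)=C[C@H]1c1c(OC)cc(OC)c2ccc(=O)oc12 | target

**Totals and risks**

Total step count: 17. Longest linear sequence: 14 steps (steps 1, 3–10, 12–15, 17).

Steps most likely to fail: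

1. Step 13. The first ring opening of the vinylogous-ester cyclobutenone may be slow, so that thermal oligomerisation of the volatile ynol ether and self-reaction of the vinylketene outrun the bimolecular cycloaddition. Fallback: the arene is carried in on the diene and the cyclohexene is built around it, setting out from acrylimide 7 and returning at phenol 29. O-Allylation of commercial 2-hydroxy-4,6-dimethoxybenzaldehyde (allyl bromide, K2CO3, DMF) would give 2,4-dimethoxy-6-(prop-2-en-1-yloxy)benzaldehyde F1. Horner–Wadsworth–Emmons olefination with lithiated diethyl (2-methylprop-2-en-1-yl)phosphonate (n-BuLi, THF) would give the (E)-aryl diene F2. Et2AlCl-promoted Diels–Alder reaction with 7 should give the endo imide adduct F3 with the same facial and regiochemical control as in step 3. MeOMgBr would then give the methyl ester F4, LiN(i-Pr)2/MeI the methylated ester F5, LiAlH4 the neopentyl alcohol F6, Dess–Martin oxidation the aldehyde F7, and Ph3P=CH2 the vinyl compound with an allyl-protected phenol F8. Deallylation with Pd(PPh3)4 and morpholine in THF would deliver 29.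

2. Step 12. Dimerisation of the monosubstituted ketene and amine-induced consumption of the ynol ether may compete with the cycloaddition. Fallback: a more electrophilic alkylchloroketene is used and chlorine is removed afterwards, setting out from acid 17 and returning at cyclobutenone 24. The dianion of 17 (LiN(i-Pr)2, 2.2 equiv, THF, −78 °C) is chlorinated with hexachloroethane to give the α-chloro acid F9. (COCl)2 converts it into the α-chloro acid chloride F10, and Et3N in the presence of 21 generates the alkylchloroketene F11, which should add to the ynol ether with the same polarity to give the 4-chlorocyclobutenone F12. Zn, AcOH and TMEDA in EtOH then remove chlorine to give 24.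

3. Step 17. Migratory insertion into the neopentyl-type vinyl group may be slow, so that reductive loss of iodine from 35 or arylation at another alkene takes over. Fallback: cross-metathesis instead of carbopalladation, setting out from iodide 35 and returning at target 36. Suzuki–Miyaura vinylation of 35 with potassium vinyltrifluoroborate (PdCl2(dppf), Cs2CO3, THF–H2O, 70 °C) gives 8-ethenyl-5,7-dimethoxy-2H-chromen-2-one F13. F13, used in excess, and 33 are joined with the second-generation Hoveyda–Grubbs catalyst (H2IMes)Cl2Ru=CH(C6H4-2-O-i-Pr) in toluene at 80 °C with loss of ethene; the hindered quaternary-allylic alkene cannot homodimerise and the E-alkene is the thermodynamic product.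

**Further compounds**

F1 | step 13 | 2,4-dimethoxy-6-(prop-2-en-1-yloxy)benzaldehyde | C=CCOc1cc(OC)cc(OC)c1C=O
F2 | step 13 | 1,5-dimethoxy-2-[(1E)-3-methylbuta-1,3-dien-1-yl]-3-(prop-2-en-1-yloxy)benzene | C=CCOc1cc(OC)cc(OC)c1/C=C/C(C)=C
F3 | step 13 | (4R)-4-benzyl-3-{[(1S,2R)-2-[2,4-dimethoxy-6-(prop-2-en-1-yloxy)phenyl]-4-methylcyclohex-3-en-1-yl]carbonyl}-1,3-oxazolidin-2-one | O=C1OC[C@@H](Cc2ccccc2)N1C(=O)[C@H]1CCC(C)=C[C@H]1c1c(OCC=C)cc(OC)cc1OC
F4 | step 13 | methyl (1S,2R)-2-[2,4-dimethoxy-6-(prop-2-en-1-yloxy)phenyl]-4-methylcyclohex-3-ene-1-carboxylate | COC(=O)[C@H]1CCC(C)=C[C@H]1c1c(OCC=C)cc(OC)cc1OC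
F5 | step 13 | methyl (1S,2S)-2-[2,4-dimethoxy-6-(prop-2-en-1-yloxy)phenyl]-1,4-dimethylcyclohex-3-ene-1-carboxylate | COC(=O)[C@@]1(C)CCC(C)=C[C@H]1c1c(OCC=C)cc(OC)cc1OC
F6 | step 13 | {(1S,2R)-2-[2,4-dimethoxy-6-(prop-2-en-1-yloxy)phenyl]-1,4-dimethylcyclohex-3-en-1-yl}methanol | OC[C@@]1(C)CCC(C)=C[C@H]1c1c(OCC=C)cc(OC)cc1OC
F7 | step 13 | (1S,2S)-2-[2,4-dimethoxy-6-(prop-2-en-1-yloxy)phenyl]-1,4-dimethylcyclohex-3-ene-1-carbaldehyde | O=C[C@@]1(C)CCC(C)=C[C@H]1c1c(OCC=C)cc(OC)cc1OC
F8 | step 13 | 2-[(1R,6R)-6-ethenyl-3,6-dimethylcyclohex-2-en-1-yl]-1,5-dimethoxy-3-(prop-2-en-1-yloxy)benzene | C=C[C@@]1(C)CCC(C)=C[C@H]1c1c(OCC=C)cc(OC)cc1OC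
F9 | step 12 | 2-chloro-2-[(1R,6R)-6-ethenyl-3,6-dimethylcyclohex-2-en-1-yl]acetic acid (both epimers at C2) | C=C[C@@]1(C)CCC(C)=C[C@H]1C(Cl)C(=O)O
F10 | step 12 | 2-chloro-2-[(1R,6R)-6-ethenyl-3,6-dimethylcyclohex-2-en-1-yl]acetyl chloride | C=C[C@@]1(C)CCC(C)=C[C@H]1C(Cl)C(=O)Cl
F11 | step 12 | 2-chloro-2-[(1R,6R)-6-ethenyl-3,6-dimethylcyclohex-2-en-1-yl]ethen-1-one | C=C[C@@]1(C)CCC(C)=C[C@H]1C(Cl)=C=O
F12 | step 12 | 4-chloro-4-[(1R,6R)-6-ethenyl-3,6-dimethylcyclohex-2-en-1-yl]-3-methoxycyclobut-2-en-1-one | C=C[C@@]1(C)CCC(C)=C[C@H]1C1(Cl)C(=O)C=C1OC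
F13 | step 17 | 8-ethenyl-5,7-dimethoxy-2H-chromen-2-one | COc1cc(OC)c2ccc(=O)oc2c1C=C
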